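**Retrosynthetic overview**

1. Target 10 ⇐ hydrogenation of the (Z)-alkenylphenol 9; the C1'=C2' alkene of the side chain is a temporary oxidation level.
2. 9 ⇐ nickel-catalysed ring-opening alkylation of 5,7-dimethoxybenzofuran 5 with nonadecylmagnesium bromide 7. This forms the bond between side-chain C2' and C3' (benzofuran C2 to the Grignard carbon), opens the furan ring and sets the phenol OH free in one operation, with no protecting group.
3. Enabling feature: the phenol oxygen on ring C1 is ortho to the chain-bearing C6, so O–C1–C6–C1'–C2' can be closed to the furan ring (O1, C7a, C3a, C3, C2) of a benzofuran, whose enol-ether C2–O bond serves as the leaving group.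
4. 5 ⇐ acid cyclodehydration of the aryloxyacetaldehyde acetal 3 ⇐ 2,4-dimethoxyphenol 1 + bromoacetaldehyde diethyl acetal 2.
5. Ring order: the benzene ring is bought; the furan ring is the only ring made (step 2) and it is opened again in step 4.

Key step: step 4

Remark: the target has no stereocentre and no stereogenic double bond, so it is achiral and no enantiomer has to be selected; compounds 1, 2 and 6 are taken as catalogue chemicals.

**Route**

Step 1
Reactants: 1 2,4-dimethoxyphenol; 2 bromoacetaldehyde diethyl acetal
Product: 3 1-(2,2-diethoxyethoxy)-2,4-dimethoxybenzene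
Conditions: K2CO3, KI (cat.), DMF, 110 °C, N2
Reagents that add atoms: none
Why: Williamson ether synthesis, in which the phenoxide of 1 displaces the primary bromide of 2 by SN2 while the acetal is inert to base.

Step 2
Reactants: 3 1-(2,2-diethoxyethoxy)-2,4-dimethoxybenzene
Product: 5 5,7-dimethoxybenzofuran, via racemic 3-ethoxy-5,7-dimethoxy-2,3-dihydrobenzofuran 4 (not isolated)
Conditions: Amberlyst-15, PhCl, reflux, EtOH distilled off
Reagents that add atoms: none
Why: Acid-catalysed cyclodehydration of an aryloxyacetaldehyde acetal (a standard benzofuran synthesis), in which the oxocarbenium ion attacks C6, the only free position ortho to the ether oxygen, in an intramolecular Friedel–Crafts reaction and loss of the second ethanol from 4 aromatises the furan ring.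

Step 3
Reactants: 6 1-bromononadecane
Product: 7 nonadecylmagnesium bromide (titrated THF solution, used directly)
Conditions: Mg turnings (I2-activated), THF, 45 °C, slow addition
Reagents that add atoms: magnesium, [Mg]
Why: Grignard formation by insertion of magnesium into the primary C–Br bond, with slow addition to keep Wurtz coupling low.

Step 4
Reactants: 5 5,7-dimethoxybenzofuran; 7 nonadecylmagnesium bromide
Product: 9 (Z)-2-(heneicos-1-en-1-yl)-4,6-dimethoxyphenol, via bromomagnesium (Z)-2-(heneicos-1-en-1-yl)-4,6-dimethoxyphenolate 8 (not isolated)
Conditions: 7 (1.5 equiv), Ni(cod)2 (5 mol %), ICy·HBF4 (10 mol %), toluene/THF, 60 °C; then 1 M HCl, 0 °C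
Reagents that add atoms: none
Why: Ni(0)–NHC binds the C2=C3 π-bond of 5 and inserts into the C2–O bond to give a six-membered aryloxy(alkenyl)nickel(II) oxanickelacycle; transmetalation with 7 puts the nonadecyl group on nickel and releases the phenoxide as its magnesium salt 8, and C(sp2)–C(sp3) reductive elimination joins benzofuran C2 to the Grignard carbon with retention of the cis geometry. The closest known reaction type is the Wenkert-type nickel-catalysed Kumada ring opening of benzofurans with Grignard reagents, combined with the Ni/NHC-catalysed alkylative coupling of aryl and alkenyl ethers with primary alkyl Grignard reagents that carry β-hydrogens. No ring is closed (the furan ring is opened) and no stereocentre is formed; the Z geometry is erased in step 5, so any E/Z or positional alkene isomers converge on the same product. The step needs C2–O cleavage in preference to the two aryl C–OMe bonds, which the enol-ether character of C2–O, the η2-precoordination of nickel to C2=C3 and the electron-rich phenoxide nature of the product should secure. It also needs reductive elimination to outrun β-hydride elimination of the alkylnickel intermediate, for which the bulky, strongly σ-donating NHC ligand is chosen.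

Step 5
Reactants: 9 (Z)-2-(heneicos-1-en-1-yl)-4,6-dimethoxyphenol
Product: 10 6-n-heneicosyl-2,4-dimethoxyphenol
Conditions: H2 (1 atm), 10% Pd/C, EtOAc, rt
Reagents that add atoms: none
Why: Heterogeneous catalytic hydrogenation saturates the disubstituted styrenyl alkene, while the phenol and the aryl methyl ethers are inert and there is no benzylic C–O bond to hydrogenolyse.

**Compound list**

1 | 2,4-dimethoxyphenol | COc1ccc(O)c(OC)c1 | starting material
2 | bromoacetaldehyde diethyl acetal (2-bromo-1,1-diethoxyethane) | CCOC(CBr)OCC | starting material
3 | 1-(2,2-diethoxyethoxy)-2,4-dimethoxybenzene | CCOC(COc1ccc(OC)cc1OC)OCC | intermediate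
4 | 3-ethoxy-5,7-dimethoxy-2,3-dihydrobenzofuran (racemic, not isolated) | CCOC1COc2c(OC)cc(OC)cc21 | intermediate
5 | 5,7-dimethoxybenzofuran | COc1cc(OC)c2occc2c1 | intermediate
6 | 1-bromononadecane | CCCCCCCCCCCCCCCCCCCBr | starting material
7 | nonadecylmagnesium bromide | CCCCCCCCCCCCCCCCCCC[Mg]Br | intermediate
8 | bromomagnesium (Z)-2-(heneicos-1-en-1-yl)-4,6-dimethoxyphenolate (not isolated) | CCCCCCCCCCCCCCCCCCC/C=C\c1cc(OC)cc(OC)c1O[Mg]Br | intermediate
9 | (Z)-2-(heneicos-1-en-1-yl)-4,6-dimethoxyphenol | CCCCCCCCCCCCCCCCCCC/C=C\c1cc(OC)cc(OC)c1O | intermediate
10 | 6-n-heneicosyl-2,4-dimethoxyphenol | CCCCCCCCCCCCCCCCCCCCCc1cc(OC)cc(OC)c1O | target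

**Step count**

Total step count: 5. Longest linear sequence: 4 steps (steps 1, 2, 4, 5); step 3 is a one-step side branch.

**Steps most likely to fail**

Step 4. β-Hydride elimination from the nonadecyl–nickel intermediate may outrun reductive elimination, so that the furan ring is opened reductively without C–C bond formation; nickel may also insert into an aryl C–OMe bond. The fallback sets out from compound 1 and comes back to the route at compound 10. O-Allylation of 1 (allyl bromide, K2CO3, acetone, reflux) should give 1-(allyloxy)-2,4-dimethoxybenzene F1. Aromatic Claisen rearrangement (N,N-diethylaniline, 190 °C) can only go to the single free ortho position and should give 2-allyl-4,6-dimethoxyphenol F2. Olefin cross-metathesis of F2 with commercial 1-eicosene (Grubbs second-generation catalyst, CH2Cl2, 40 °C) should form the same C2'–C3' connection as a double bond in (E)-2-(heneicos-2-en-1-yl)-4,6-dimethoxyphenol F3; any Z isomer formed alongside is of no consequence. Hydrogenation of F3 under the conditions of step 5 should then give 10.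

Step 2. Ring closure has to occur at C6, which is meta to both methoxy groups, so intermolecular Friedel–Crafts alkylation at the more electron-rich C3 and C5 positions of a second molecule (oligomerisation) may compete. The fallback sets out from compound 1 and comes back at compound 5. Magnesium-mediated ortho-formylation (MgCl2, Et3N, paraformaldehyde, MeCN, reflux) should give 2-hydroxy-3,5-dimethoxybenzaldehyde F4, with the formyl group exclusively ortho to the hydroxyl. O-Alkylation with chloroacetic acid (NaOH, H2O, reflux; then acidification) should give (2-formyl-4,6-dimethoxyphenoxy)acetic acid F5. Perkin-type cyclisation with decarboxylation (Ac2O, NaOAc, AcOH, reflux) should then deliver 5.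

Step 3. Wurtz-type homocoupling of the waxy long-chain bromide at the magnesium surface, or incomplete insertion, may leave too little active Grignard reagent. The fallback sets out from compound 5 and comes back at compound 9, and it avoids organomagnesium chemistry altogether. Hydroboration of commercial 1-nonadecene with 9-BBN (THF, rt) should give B-nonadecyl-9-borabicyclo[3.3.1]nonane F6. This is used as the nucleophile in a nickel/NHC-catalysed alkyl Suzuki-type C–O coupling with 5 (Ni(cod)2, IPr·HCl, CsF, toluene, 100 °C), which should open the furan ring to 9.

**Further compounds**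

F1 | step 4 | 1-(allyloxy)-2,4-dimethoxybenzene | C=CCOc1ccc(OC)cc1OC
F2 | step 4 | 2-allyl-4,6-dimethoxyphenol | C=CCc1cc(OC)cc(OC)c1O
F3 | step 4 | (E)-2-(heneicos-2-en-1-yl)-4,6-dimethoxyphenol | CCCCCCCCCCCCCCCCCC/C=C/Cc1cc(OC)cc(OC)c1O
F4 | step 2 | 2-hydroxy-3,5-dimethoxybenzaldehyde | O=Cc1cc(OC)cc(OC)c1O
F5 | step 2 | (2-formyl-4,6-dimethoxyphenoxy)acetic acid | O=Cc1cc(OC)cc(OC)c1OCC(=O)O
F6 | step 3 | B-nonadecyl-9-borabicyclo[3.3.1]nonane | CCCCCCCCCCCCCCCCCCCB1C2CCCC1CCC2
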